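**Retrosynthetic overview**

1. The target is opened at the ring bond between the side-chain-bearing CH and the CMe2 carbon. The resulting open chain, a (Z)-allylsilane ending in an enantiopure tertiary bromohydrin ester, should close the cyclohexane by a bromiranium/allylsilane cyclisation that sets the ring CH cis to the pre-set C–Br and leaves the exocyclic C=CH2.
2. That open chain is assembled in one flask from three pieces: a 1-alkyne carrying the bromohydrin ester, Me3SiCH2MgCl, and the fully functionalised (Z)-allylic bromide of the side chain. Syn-silylmethylcupration of the alkyne followed by Pd-catalysed allylation forms the bond between the future ring CH and the side-chain CH2.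
3. Enabling feature: in the cyclohexane ring the CH that carries the side chain lies between the CMe2 carbon and the C(=CH2) carbon, and the side-chain CH2 bonded to it is allylic to the C(Me)=CH olefin. With the ring bond CH–CMe2 opened, that CH and the C(=CH2) carbon are the two carbons of a terminal alkyne, so the CH–CH2 bond joins an alkenylmetal carbon to an allylic electrophile.
4. Alkyne piece: 5-bromo-2-methylpent-2-ene, acetylide alkylation, Shi epoxidation, bromide opening, tetrafluorobenzoate. Side-chain piece: but-2-yn-1-ol, (Z)-iodide, Weinreb acylation, halide exchange, CBS reduction, acetate, allylic bromide.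
5. Ring order: no ring is present before the last step; the single six-membered carbocycle is closed in step 13.

Key step: step 12

Assumption: the trisubstituted alkenyl group is taken to act as the large ketone substituent in the CBS reduction, and the five small starting materials (compounds 1, 2, 7, 11 and 19 below) are taken as commercial.

**Route**

Step 1
Reactants: 1 5-bromo-2-methylpent-2-ene; 2 lithium acetylide–ethylenediamine complex
Product: 3 6-methylhept-5-en-1-yne
Conditions: DMSO, 10 °C → rt
Reagents that add atoms: none
Why: SN2 alkylation of the acetylide anion by the primary bromide (acetylide alkylation) should give the 1-alkyne without touching the trisubstituted olefin, and no stereocentre is formed.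

Step 2
Reactants: 3 6-methylhept-5-en-1-yne
Product: 4 (3R)-3-(but-3-yn-1-yl)-2,2-dimethyloxirane
Conditions: D-fructose-derived Shi ketone (0.3 equiv), Oxone (2KHSO5·KHSO4·K2SO4), K2CO3, Bu4NHSO4, MeCN–CH2(OMe)2, aq. Na2B4O7/Na2EDTA buffer, 0 °C
Reagents that add atoms: Oxone, active component potassium peroxymonosulfate KHSO5, [K+].[O-]S(=O)(=O)OO
Why: Shi epoxidation, in which the chiral dioxirane transfers oxygen to the electron-rich trisubstituted olefin through a spiro transition state that with the D-fructose-derived ketone should set the (R) configuration at the epoxide CH, while the alkyne is inert.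

Step 3
Reactants: 4 (3R)-3-(but-3-yn-1-yl)-2,2-dimethyloxirane
Product: 5 (3S)-3-bromo-2-methylhept-6-yn-2-ol
Conditions: Li2NiBr4 (0.4 M in THF), THF, 0 °C → rt; aq. work-up
Reagents that add atoms: Li2NiBr4 (dilithium tetrabromonickelate), [Li+].[Li+].[Ni+2].[Br-].[Br-].[Br-].[Br-]
Why: SN2 opening of the epoxide by soft nucleophilic bromide at the less substituted CH carbon with inversion (regioselective halohydrin formation) should give the (S)-secondary bromide and keep the tertiary C–O bond.

Step 4
Reactants: 5 (3S)-3-bromo-2-methylhept-6-yn-2-ol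
Product: 6 (3S)-3-bromo-2-methylhept-6-yn-2-yl 2,3,5,6-tetrafluorobenzoate
Conditions: 2,3,5,6-tetrafluorobenzoyl chloride, Et3N, DMAP (0.2 equiv), CH2Cl2, 0 °C → rt
Reagents that add atoms: 2,3,5,6-tetrafluorobenzoyl chloride, O=C(Cl)c1c(F)c(F)cc(F)c1F
Why: DMAP-catalysed acylation of the tertiary alcohol, under conditions too weakly basic to close the bromohydrin back to the epoxide, installs an electron-poor carboxylate as the later leaving group and leaves the C–Br stereocentre untouched.

Step 5
Reactants: 7 but-2-yn-1-ol
Product: 9 (2Z)-3-iodobut-2-en-1-ol, via cyclic vinylalanate 8 (not isolated)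
Conditions: NaAlH2(OCH2CH2OMe)2 (Red-Al), THF, 0 °C → rt; EtOAc; then I2, THF, −78 → 0 °C
Reagents that add atoms: iodine, [I][I]
Why: Hydroxyl-directed trans-hydroalumination delivers hydride to the proximal and aluminium to the distal alkyne carbon within a five-membered alkoxyalanate, and iodinolysis of the C–Al bond with retention should give only the Z-iodide (hydroalumination–iodination).

Step 6
Reactants: 9 (2Z)-3-iodobut-2-en-1-ol
Product: 10 tert-butyl{[(2Z)-3-iodobut-2-en-1-yl]oxy}dimethylsilane
Conditions: TBSCl, imidazole, CH2Cl2, rt
Reagents that add atoms: tert-butyldimethylsilyl chloride (TBSCl), CC(C)(C)[Si](C)(C)Cl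
Why: Silyl ether formation protects the primary alcohol against the organolithium chemistry of the next step, and no stereocentre is involved.

Step 7
Reactants: 10 tert-butyl{[(2Z)-3-iodobut-2-en-1-yl]oxy}dimethylsilane; 11 2-chloro-N-methoxy-N-methylacetamide
Product: 14 (3Z)-5-[(tert-butyldimethylsilyl)oxy]-1-chloro-3-methylpent-3-en-2-one, via alkenyllithium 12 (not isolated), via tetrahedral lithium adduct 13 (not isolated)
Conditions: t-BuLi (2.0 equiv), Et2O, −78 °C; then 11, −78 → −20 °C; aq. NH4Cl
Reagents that add atoms: none
Why: Iodine–lithium exchange proceeds with retention of olefin geometry and the Weinreb ketone synthesis stops at the chelated tetrahedral adduct, so a single acylation should give the Z-chloromethyl enone.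

Step 8
Reactants: 14 (3Z)-5-[(tert-butyldimethylsilyl)oxy]-1-chloro-3-methylpent-3-en-2-one
Product: 15 (3Z)-1-bromo-5-[(tert-butyldimethylsilyl)oxy]-3-methylpent-3-en-2-one
Conditions: LiBr (10 equiv), acetone, rt, repeated once
Reagents that add atoms: LiBr, [Li+].[Br-]
Why: Finkelstein exchange at the carbonyl-activated primary carbon (SN2) is fast and should be driven to the bromide by excess LiBr without touching the olefin geometry.

Step 9
Reactants: 15 (3Z)-1-bromo-5-[(tert-butyldimethylsilyl)oxy]-3-methylpent-3-en-2-one
Product: 16 (2R,3Z)-1-bromo-5-[(tert-butyldimethylsilyl)oxy]-3-methylpent-3-en-2-ol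
Conditions: (R)-Me-CBS oxazaborolidine (0.2 equiv), catecholborane, toluene, −78 °C
Reagents that add atoms: none
Why: Corey–Bakshi–Shibata reduction, in which the oxazaborolidine–borane complex binds the ketone with the trisubstituted alkenyl group as the large substituent and delivers hydride to one carbonyl face, so the (R)-catalyst should give the (R)-bromohydrin by 1,2-reduction only.

Step 10
Reactants: 16 (2R,3Z)-1-bromo-5-[(tert-butyldimethylsilyl)oxy]-3-methylpent-3-en-2-ol
Product: 17 (2R,3Z)-1-bromo-5-[(tert-butyldimethylsilyl)oxy]-3-methylpent-3-en-2-yl acetate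
Conditions: Ac2O, pyridine, DMAP (cat.), CH2Cl2, 0 °C
Reagents that add atoms: acetic anhydride, CC(=O)OC(C)=O
Why: O-Acylation of the secondary alcohol is faster than base-induced epoxide closure of the bromohydrin and does not affect the stereocentre.

Step 11
Reactants: 17 (2R,3Z)-1-bromo-5-[(tert-butyldimethylsilyl)oxy]-3-methylpent-3-en-2-yl acetate
Product: 18 (2R,3Z)-1,5-dibromo-3-methylpent-3-en-2-yl acetate
Conditions: Ph3PBr2, CH2Cl2, 0 °C → rt
Reagents that add atoms: dibromotriphenylphosphorane Ph3PBr2, BrP(Br)(c1ccccc1)(c1ccccc1)c1ccccc1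
Why: The primary allylic silyl ether is converted directly into the bromide through an alkoxyphosphonium bromide (Appel-type SN2 displacement at the CH2 carbon), which should retain the Z geometry and leave the acetate and the other bromide untouched.

Step 12
Reactants: 6 (3S)-3-bromo-2-methylhept-6-yn-2-yl 2,3,5,6-tetrafluorobenzoate; 19 (trimethylsilyl)methylmagnesium chloride; 18 (2R,3Z)-1,5-dibromo-3-methylpent-3-en-2-yl acetate
Product: 22 (2R,3Z,6Z,10S)-2-acetoxy-1,10-dibromo-3,11-dimethyl-7-[(trimethylsilyl)methyl]dodeca-3,6-dien-11-yl 2,3,5,6-tetrafluorobenzoate, via alkenylcopper 20 (not isolated), via alkenylzinc bromide 21 (not isolated)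
Conditions: 19, CuBr·SMe2, Et2O–Me2S, −40 °C; then 6, −40 → −15 °C; then ZnBr2 (THF), Pd(PPh3)4 (5 mol %), 18, −20 → 0 °C
Reagents that add atoms: none
Why: (Me3SiCH2)Cu adds syn across the terminal alkyne of 6 with copper on the terminal carbon, so the future ring CH becomes a nucleophilic alkenyl carbon cis to the CH2SiMe3 group; after transmetalation to zinc, oxidative addition of zerovalent palladium to the primary allylic C–Br bond of 18, transmetalation and reductive elimination at the unhindered CH2 terminus should form the CH–CH2 bond. The closest known reaction types are the carbocupration of 1-alkynes by α-silylalkylcopper reagents and the Negishi coupling of alkenylmetals with allylic halides. No ring is closed and no stereocentre is created here; instead the step fixes the Z geometry of the new trisubstituted allylsilane (syn addition, then coupling with retention), which is the element that will place the side chain equatorial and cis to bromine in the later chair cyclisation, and it plants the silicon that will dictate the exocyclic position of the ring olefin. The step needs regioselective carbometalation (secured by the unbranched alkyl chain of the 1-alkyne), attack at the CH2 and not the C(Me) terminus of the allyl unit (secured by the fully substituted γ-carbon and the palladium-mediated pathway), retention of the Z geometry of 18 (coupling faster than syn–anti exchange at the tertiary allyl terminus) and chemoselectivity over the secondary bromide, the primary bromide and both esters (organocopper and organozinc species should not attack them at low temperature). The precursors are a seven-carbon alkyne unit, a one-carbon Grignard reagent and a six-carbon bromide, and the product holds every carbon of the target in the correct sequence.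

Step 13
Reactants: 22 (2R,3Z,6Z,10S)-2-acetoxy-1,10-dibromo-3,11-dimethyl-7-[(trimethylsilyl)methyl]dodeca-3,6-dien-11-yl 2,3,5,6-tetrafluorobenzoate
Product: 25 (2R,3Z)-1-bromo-5-[(1R,3S)-3-bromo-2,2-dimethyl-6-methylidenecyclohexyl]-3-methylpent-3-en-2-yl acetate, via bromiranium ion 23 (not isolated), via β-silyl cation 24 (not isolated)
Conditions: (CF3)2CHOH, 2,6-di-tert-butylpyridine, high dilution, 0 °C → rt
Reagents that add atoms: none
Why: Proposed new method: solvolytic ionisation of the tertiary tetrafluorobenzoate with anchimeric assistance by the neighbouring bromine should give the enantiopure bromiranium ion 23 without any external electrophilic bromine source (which would attack the allylsilane), the nucleophilic Z-allylsilane then attacks the tertiary iranium carbon through a chair transition state (6-endo closure, bromine and side chain both equatorial, hence cis and (R) at the new ring CH), and the β-silyl cation 24 loses silicon to give only the exocyclic methylene; the closest known reaction types are the enantiospecific arene-terminated polyene cyclisation of bromiranium ions generated from enantiopure bromohydrin esters and the allylsilane-terminated epoxy-olefin cyclisation.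

**Compound list**

1 | 5-bromo-2-methylpent-2-ene | CC(C)=CCCBr | starting material
2 | lithium acetylide–ethylenediamine complex | [Li+].[C-]#C.NCCN | starting material
3 | 6-methylhept-5-en-1-yne | C#CCCC=C(C)C | intermediate
4 | (3R)-3-(but-3-yn-1-yl)-2,2-dimethyloxirane | C#CCC[C@H]1OC1(C)C | intermediate
5 | (3S)-3-bromo-2-methylhept-6-yn-2-ol | C#CCC[C@H](Br)C(C)(C)O | intermediate
6 | (3S)-3-bromo-2-methylhept-6-yn-2-yl 2,3,5,6-tetrafluorobenzoate | C#CCC[C@H](Br)C(C)(C)OC(=O)c1c(F)c(F)cc(F)c1F | intermediate
7 | but-2-yn-1-ol | CC#CCO | starting material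
8 | sodium 2,2-bis(2-methoxyethoxy)-3-methyl-2,5-dihydro-1,2-oxaluminol-2-uide (cyclic vinylalanate) | CC1=CCO[Al-]1(OCCOC)OCCOC.[Na+] | intermediate (not isolated)
9 | (2Z)-3-iodobut-2-en-1-ol | I/C(C)=C\CO | intermediate
10 | tert-butyl{[(2Z)-3-iodobut-2-en-1-yl]oxy}dimethylsilane | I/C(C)=C\CO[Si](C)(C)C(C)(C)C | intermediate
11 | 2-chloro-N-methoxy-N-methylacetamide | CON(C)C(=O)CCl | starting material
12 | (2E)-4-[(tert-butyldimethylsilyl)oxy]but-2-en-2-yllithium (lithium cis to CH2OTBS) | [Li]/C(C)=C\CO[Si](C)(C)C(C)(C)C | intermediate (not isolated)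
13 | lithium (3Z)-5-[(tert-butyldimethylsilyl)oxy]-1-chloro-2-[methoxy(methyl)amino]-3-methylpent-3-en-2-olate | [Li+].[O-]C(CCl)(N(C)OC)/C(C)=C\CO[Si](C)(C)C(C)(C)C | intermediate (not isolated)
14 | (3Z)-5-[(tert-butyldimethylsilyl)oxy]-1-chloro-3-methylpent-3-en-2-one | ClCC(=O)/C(C)=C\CO[Si](C)(C)C(C)(C)C | intermediate
15 | (3Z)-1-bromo-5-[(tert-butyldimethylsilyl)oxy]-3-methylpent-3-en-2-one | BrCC(=O)/C(C)=C\CO[Si](C)(C)C(C)(C)C | intermediate
16 | (2R,3Z)-1-bromo-5-[(tert-butyldimethylsilyl)oxy]-3-methylpent-3-en-2-ol | BrC[C@H](O)/C(C)=C\CO[Si](C)(C)C(C)(C)C | intermediate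
17 | (2R,3Z)-1-bromo-5-[(tert-butyldimethylsilyl)oxy]-3-methylpent-3-en-2-yl acetate | BrC[C@H](OC(C)=O)/C(C)=C\CO[Si](C)(C)C(C)(C)C | intermediate
18 | (2R,3Z)-1,5-dibromo-3-methylpent-3-en-2-yl acetate | BrC[C@H](OC(C)=O)/C(C)=C\CBr | intermediate
19 | (trimethylsilyl)methylmagnesium chloride | C[Si](C)(C)C[Mg]Cl | starting material
20 | [(1Z,5S)-5-bromo-6-methyl-6-(2,3,5,6-tetrafluorobenzoyloxy)-2-(trimethylsilylmethyl)hept-1-en-1-yl]copper | C[Si](C)(C)C/C(CC[C@H](Br)C(C)(C)OC(=O)c1c(F)c(F)cc(F)c1F)=C\[Cu] | intermediate (not isolated)
21 | [(1Z,5S)-5-bromo-6-methyl-6-(2,3,5,6-tetrafluorobenzoyloxy)-2-(trimethylsilylmethyl)hept-1-en-1-yl]zinc bromide | C[Si](C)(C)C/C(CC[C@H](Br)C(C)(C)OC(=O)c1c(F)c(F)cc(F)c1F)=C\[Zn]Br | intermediate (not isolated)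
22 | (2R,3Z,6Z,10S)-2-acetoxy-1,10-dibromo-3,11-dimethyl-7-[(trimethylsilyl)methyl]dodeca-3,6-dien-11-yl 2,3,5,6-tetrafluorobenzoate | C[Si](C)(C)C/C(CC[C@H](Br)C(C)(C)OC(=O)c1c(F)c(F)cc(F)c1F)=C\C/C=C(/C)[C@H](CBr)OC(C)=O | intermediate
23 | bromiranium ion from 22 (bromine bridging the former CHBr and CMe2 carbons, configuration at the ring CH as in 22) | C[Si](C)(C)C/C(CC[C@@H]1[Br+]C1(C)C)=C\C/C=C(/C)[C@H](CBr)OC(C)=O | intermediate (not isolated)
24 | tertiary β-silyl cyclohexyl cation (ring closed, CH2SiMe3 on the cationic carbon) | C[Si](C)(C)C[C+]1CC[C@H](Br)C(C)(C)[C@@H]1C/C=C(/C)[C@H](CBr)OC(C)=O | intermediate (not isolated)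
25 | (2R,3Z)-1-bromo-5-[(1R,3S)-3-bromo-2,2-dimethyl-6-methylidenecyclohexyl]-3-methylpent-3-en-2-yl acetate | C=C1CC[C@H](Br)C(C)(C)[C@@H]1C/C=C(/C)[C@H](CBr)OC(C)=O | target

**Step count and risks**

Total steps: 13. Longest linear sequence: 9 steps (steps 5 to 13, from but-2-yn-1-ol).

Most likely to fail, step 13 (Proposed new method). What may go wrong: protodesilylation of the allylsilane before ionisation, capture of the bromiranium ion by carboxylate or solvent instead of the olefin, or erosion of its configuration by bromine transfer between olefins. The fallback uses known chemistry and sets out from 3 and 18. Cp2ZrCl2-catalysed methylalumination of 3 with AlMe3 (ClCH2CH2Cl, rt) gives dimethyl[(1E)-2,6-dimethylhepta-1,5-dien-1-yl]alane F1. This is coupled in the same flask with 18 under Pd(PPh3)4 catalysis to give (2R,3Z,6E)-1-bromo-3,7,11-trimethyldodeca-3,6,10-trien-2-yl acetate F2. Treatment of F2 with Et2SBr·SbCl5Br in MeNO2 at −25 °C (reagent-induced bromonium polyene cyclisation ended by proton loss) should give 25, where the fallback rejoins the route. Because an achiral bromine donor cannot choose between the olefin faces and proton loss is not regiospecific, 25 would form together with its ring diastereomer and endocyclic olefin isomers and would have to be separated on AgNO3-impregnated silica and by HPLC.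

Second, step 12. What may go wrong: ionisation of the activated tertiary ester by the Lewis acidic zinc and magnesium salts, or loss of regiocontrol (CH2 versus C(Me) terminus) and of Z geometry during the zinc/palladium allyl transfer. The fallback sets out from the alkenylcopper 20. Quenching with I2 gives the isolable (3S,6Z)-3-bromo-7-iodo-2-methyl-6-(trimethylsilylmethyl)hept-6-en-2-yl 2,3,5,6-tetrafluorobenzoate F3. Miyaura borylation (B2pin2, PdCl2(dppf), KOAc, dioxane, 60 °C) converts it into (3S,6Z)-3-bromo-2-methyl-7-(4,4,5,5-tetramethyl-1,3,2-dioxaborolan-2-yl)-6-(trimethylsilylmethyl)hept-6-en-2-yl 2,3,5,6-tetrafluorobenzoate F4. Suzuki–Miyaura coupling of F4 with 18 (Pd(PPh3)4, K3PO4, THF–H2O, rt), free of zinc and magnesium salts, rejoins the route at 22.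

Third, step 3. What may go wrong: loss of regiocontrol in the epoxide opening (bromide attack at the tertiary carbon) or Lewis-acid-induced rearrangement of the epoxide to a ketone. The fallback sets out from 3. NBS in THF–water gives racemic 3-bromo-2-methylhept-6-yn-2-ol F5, whose regiochemistry is fixed by Markovnikov opening of the bromonium ion by water. Acylation as in step 4 gives racemic 3-bromo-2-methylhept-6-yn-2-yl 2,3,5,6-tetrafluorobenzoate F6. Preparative HPLC on a chiral stationary phase then delivers the (S)-enantiomer, which is 6, where the fallback rejoins the route.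

Further compounds
F1 | step 13 | dimethyl[(1E)-2,6-dimethylhepta-1,5-dien-1-yl]alane | C[Al](C)/C=C(\C)CCC=C(C)C
F2 | step 13 | (2R,3Z,6E)-1-bromo-3,7,11-trimethyldodeca-3,6,10-trien-2-yl acetate | CC(C)=CCC/C(C)=C/C/C=C(/C)[C@H](CBr)OC(C)=O
F3 | step 12 | (3S,6Z)-3-bromo-7-iodo-2-methyl-6-(trimethylsilylmethyl)hept-6-en-2-yl 2,3,5,6-tetrafluorobenzoate | C[Si](C)(C)C/C(CC[C@H](Br)C(C)(C)OC(=O)c1c(F)c(F)cc(F)c1F)=C\I
F4 | step 12 | (3S,6Z)-3-bromo-2-methyl-7-(4,4,5,5-tetramethyl-1,3,2-dioxaborolan-2-yl)-6-(trimethylsilylmethyl)hept-6-en-2-yl 2,3,5,6-tetrafluorobenzoate | C[Si](C)(C)C/C(CC[C@H](Br)C(C)(C)OC(=O)c1c(F)c(F)cc(F)c1F)=C\B1OC(C)(C)C(C)(C)O1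
F5 | step 3 | racemic 3-bromo-2-methylhept-6-yn-2-ol | C#CCCC(Br)C(C)(C)O
F6 | step 3 | racemic 3-bromo-2-methylhept-6-yn-2-yl 2,3,5,6-tetrafluorobenzoate | C#CCCC(Br)C(C)(C)OC(=O)c1c(F)c(F)cc(F)c1F
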